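(The readings were generated by integration with constants of no real substance; scatter was added.)

Every mole of the limiting reagent stays on the books. I take substrate and coupling partner to be spent mole for mole, so the lesser charge bounds the target, and whatever of that charge has reacted and is not target at the end has passed through target and been lost.

| setting | summer | winter | Thursday's | Tuesday's | Sunday's |
|---|---|---|---|---|---|
| substrate | 0.36 M | 0.69 M | 0.25 M | 0.40 M | 0.60 M |
| coupling partner | 0.30 M | 0.30 M | 0.300 M | 0.300 M | 0.300 M |
| catalyst | 0.50 mM | 0.50 mM | 0.50 mM | 0.50 mM | 0.50 mM |
| added ligand | 0.41 mM | 0.41 mM | 0.41 mM | 0.41 mM | 0.41 mM |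
| remark | run made earlier | run made earlier |  |  |  |
| time |  |  | 50 min | 50 min | 50 min |

- summer (time / min: target / %): 2.00: 44; 4.00: 59; 8.00: 62; 12.0: 59; 25.0: 41
- winter (time / min: target / %): 5.00: 35; 10.0: 36; 15.0: 29; 20.0: 26; 25.0: 24

(standard deviation of a reading: 1.5 percentage points)

- "hardly changes" means that all values lie within two and a half points (for a concentration: within two and a half percent of the largest)

* [target] at the end for Thursday's, Tuesday's, Sunday's, in this order
* the course of these numbers from the first flask to the last (falls, then rises / rises, then falls / falls all the way / hardly changes / rises all the way)

The limiting reagent is the substrate in Thursday's flask, and the coupling partner in Tuesday's and Sunday's. The loss is the entry I need first. In the summer run the target falls from 59% at 12.0 min to 41% at 25.0 min, and read as a first-order decay this gives 0.0280 min⁻¹. The winter run, from 36% at 10.0 min to 24% at 25.0 min, reads 0.0270 min⁻¹.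

So I follow one molecule of target and ask for its survival chance, the fraction of target born at the start that is still target after the time asked, exp(−kt): 0.247. I book each molecule as born at the start, since the summer run already shows 59% at 4.00 min, a time much shorter than 50 min.

Thursday's books then close with 0.0617 M as c(target), 0.188 M lost from target, and 0.0500 M of coupling partner over. Tuesday's close with 0.0740 M as c(target), 0.226 M lost, and 0.100 M of substrate over. Sunday's hold the same two entries, with 0.300 M of substrate over. My row therefore rises and then hardly changes.

The forecast gives 0.075 M, 0.09 M and 0.1 M, rises all the way, holding that “Decay looks like target alone”, and its last point stands above mine.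

The flasks give 0.0586 M, 0.0675 M and 0.0645 M, rises, then falls, whereas my row ran level from Tuesday's to Sunday's and stood above these values at each flask.

    substrate + coupling partner + catalyst → target + catalyst, rate k1*[substrate]*[coupling partner]*[catalyst]/(1 + ([substrate]/sat1)) (0.710 M, k = 5700 L² mol⁻² min⁻¹)
    catalyst + added ligand ⇌ idle complex, settled at all times (K = 1800 L mol⁻¹)
    target → over-reaction product (k = 0.0320 min⁻¹)

In Thursday's flask the target, each step taken net, is made 9.46 times faster than it is used up at 1.96 min. At 50.0 min in Thursday's flask the rate of making, each step taken net, is 0.0188 of the rate of loss. The survival chance over half the time, 0.497, takes Thursday's target from 50.0% at 25.0 min to 24.8%, and the flask holds 23.4%. In Sunday's flask it takes 23.9% to 11.9%, and the flask holds 10.8%.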